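**Retrosynthetic overview**
1. The strategy rests on the α-ketol of ring C. The C4 ketone carbon is bonded directly to the fully substituted carbinol C3, which carries OH, ring B and C2H2–O1. C3–C4 is therefore cut with reversed polarity: C4 becomes an acyl anion drawn from a ring-A aldehyde, and C3 becomes a ring-B aryl ketone held through O1–C2.
2. Keto aldehyde 16 comes from O1–C2 ether formation between salicylaldehyde 7 (ring A) and bromo ketone 15 (ring B).
3. Both prenyl groups arise by aromatic Claisen shifts of aryl 1,1-dimethylallyl ethers. For C8 the shift goes to the only free ortho carbon, and for C3' it goes to the carbon favoured by the chelated 2'-OH.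
4. 5-OH and 4'-OH travel as allyl ethers and are freed together by palladium under near-neutral conditions. A late Lewis-acid cleavage of a 5-methyl ether or an acidic acetal removal would endanger the C3 carbinol (loss of water to the isoflavone), the 2'-OMe group and the o-prenylphenol.
5. Rings A and B are bought as arenes. Ring C is the only ring formed, in step 13, which also sets C3, the only stereocentre.

Key step: step 13

Assumption: on the usual model (E-enaminol, O–H···O=C hydrogen bond, ring B turned away from the azolium), the handedness of the salt, made from cis-1-amino-2-indanol, is taken to decide the configuration at C3. The sense has to be checked on 17 (ECD or X-ray of a heavy-atom derivative), and of the two equally available mirror-image salts the one that gives 3S is chosen by trial.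

Flavonoid numbering is used throughout, and prenyl means 3-methylbut-2-en-1-yl.

**Step 1**
Reactants: 1 2,4,6-trimethoxybenzaldehyde
Product: 2 2,6-dihydroxy-4-methoxybenzaldehyde
Conditions: AlCl3 (4 equiv), CH2Cl2, 0 °C → reflux; then ice/1 M HCl
Reagents that add atoms: none
Why: Chelation-controlled aryl methyl ether cleavage, in which AlCl3 bridges the formyl oxygen and each flanking methoxy oxygen so that chloride removes only the two ortho methyl groups (the same reaction type turns 2,6-dimethoxybenzaldehyde into 2,6-dihydroxybenzaldehyde) while the unchelated 4-OMe stays.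

**Step 2**
Reactants: 2 2,6-dihydroxy-4-methoxybenzaldehyde; 3 3-chloro-3-methylbut-1-yne
Product: 4 2-hydroxy-4-methoxy-6-[(2-methylbut-3-yn-2-yl)oxy]benzaldehyde
Conditions: 3 (1.1 equiv), K2CO3 (1.2 equiv), KI (cat.), CuI (cat.), acetone, N2, reflux
Reagents that add atoms: none
Why: Copper-assisted Williamson-type O-alkylation with a tertiary propargylic chloride, in which only one of the two equivalent hydroxyls can be hydrogen-bonded to the formyl oxygen at a time, the free one reacts, and the remaining one is then locked in the chelate, which should stop the reaction at the monoether.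

**Step 3**
Reactants: 4 2-hydroxy-4-methoxy-6-[(2-methylbut-3-yn-2-yl)oxy]benzaldehyde
Product: 5 2-(allyloxy)-4-methoxy-6-[(2-methylbut-3-yn-2-yl)oxy]benzaldehyde
Conditions: allyl bromide, K2CO3, DMF, 50 °C
Reagents that add atoms: allyl bromide, C=CCBr
Why: Williamson ether synthesis, in which the reactive primary allylic bromide in DMF overcomes the hydrogen bond of the last phenol at a temperature far below that of a propargyl Claisen shift.

**Step 4**
Reactants: 5 2-(allyloxy)-4-methoxy-6-[(2-methylbut-3-yn-2-yl)oxy]benzaldehyde
Product: 6 2-(allyloxy)-4-methoxy-6-[(2-methylbut-3-en-2-yl)oxy]benzaldehyde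
Conditions: H2 (1 atm, 1 equiv uptake), Pd/CaCO3 poisoned with Pb(OAc)2 (Lindlar catalyst), quinoline, EtOAc, rt
Reagents that add atoms: none
Why: Lindlar semihydrogenation, in which the terminal alkyne binds to the poisoned palladium surface far more strongly than any alkene, so the reduction should stop at the 1,1-dimethylallyl ether and leave the O-allyl group and the aldehyde alone.

**Step 5**
Reactants: 6 2-(allyloxy)-4-methoxy-6-[(2-methylbut-3-en-2-yl)oxy]benzaldehyde
Product: 7 6-(allyloxy)-2-hydroxy-4-methoxy-3-(3-methylbut-2-en-1-yl)benzaldehyde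
Conditions: N,N-diethylaniline, Ar, 130 °C
Reagents that add atoms: none
Why: Aromatic Claisen rearrangement, in which the [3,3] shift turns the 1,1-dimethylallyl unit into a prenyl group at the only free ortho carbon (the other carries CHO) and frees exactly the phenol that becomes O1, while the gem-dimethyl ether migrates well below the temperature that the simple O-allyl ether needs.

**Step 6**
Reactants: 8 2,4-dihydroxyacetophenone; 3 3-chloro-3-methylbut-1-yne
Product: 9 1-{2-hydroxy-4-[(2-methylbut-3-yn-2-yl)oxy]phenyl}ethan-1-one
Conditions: 3 (1.2 equiv), K2CO3, KI (cat.), CuI (cat.), acetone, N2, reflux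
Reagents that add atoms: none
Why: Copper-assisted Williamson-type O-alkylation that takes place at the free 4-OH, because the 2-OH is held in the hydrogen-bonded chelate with the acetyl group.

**Step 7**
Reactants: 9 1-{2-hydroxy-4-[(2-methylbut-3-yn-2-yl)oxy]phenyl}ethan-1-one
Product: 10 1-{2-hydroxy-4-[(2-methylbut-3-en-2-yl)oxy]phenyl}ethan-1-one
Conditions: H2 (1 atm, 1 equiv uptake), Pd/CaCO3 poisoned with Pb(OAc)2 (Lindlar catalyst), quinoline, EtOAc, rt
Reagents that add atoms: none
Why: Lindlar semihydrogenation of a terminal alkyne, which should stop at the alkene and does not touch the aryl ketone.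

**Step 8**
Reactants: 10 1-{2-hydroxy-4-[(2-methylbut-3-en-2-yl)oxy]phenyl}ethan-1-one
Product: 11 1-[2,4-dihydroxy-3-(3-methylbut-2-en-1-yl)phenyl]ethan-1-one
Conditions: N,N-diethylaniline, Ar, 130–140 °C
Reagents that add atoms: none
Why: Aromatic Claisen rearrangement, in which the 2-hydroxyacetophenone chelate localises double-bond character in C3–C4 and so directs migration to C3 between the two oxygens, as is long established for 4-O-allylresacetophenone (any 5-prenyl isomer would be removed by chromatography).

**Step 9**
Reactants: 11 1-[2,4-dihydroxy-3-(3-methylbut-2-en-1-yl)phenyl]ethan-1-one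
Product: 12 1-[4-(allyloxy)-2-hydroxy-3-(3-methylbut-2-en-1-yl)phenyl]ethan-1-one
Conditions: allyl bromide (1.05 equiv), K2CO3, acetone, reflux
Reagents that add atoms: allyl bromide, C=CCBr
Why: Williamson ether synthesis that is selective for the more acidic, unchelated 4-OH over the hydrogen-bonded and doubly flanked 2-OH.

**Step 10**
Reactants: 12 1-[4-(allyloxy)-2-hydroxy-3-(3-methylbut-2-en-1-yl)phenyl]ethan-1-one
Product: 13 1-[4-(allyloxy)-2-methoxy-3-(3-methylbut-2-en-1-yl)phenyl]ethan-1-one
Conditions: MeI (excess), K2CO3, DMF, 40 °C
Reagents that add atoms: iodomethane, CI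
Why: Williamson methylation of the remaining chelated phenol, which the small electrophile and the polar aprotic solvent make feasible with a base too weak to enolise the ketone.

**Step 11**
Reactants: 13 1-[4-(allyloxy)-2-methoxy-3-(3-methylbut-2-en-1-yl)phenyl]ethan-1-one
Product: 15 2-bromo-1-[4-(allyloxy)-2-methoxy-3-(3-methylbut-2-en-1-yl)phenyl]ethan-1-one, via silyl enol ether 14 (not isolated)
Conditions: TMSOTf (1.1 equiv), Et3N (1.2 equiv), CH2Cl2, 0 °C; pentane, decant from the ammonium salt, concentrate; NBS (1.0 equiv), THF, −78 → 0 °C; aq. work-up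
Reagents that add atoms: N-bromosuccinimide, O=C1CCC(=O)N1Br; trimethylsilyl trifluoromethanesulfonate, C[Si](C)(C)OS(=O)(=O)C(F)(F)F (its silyl group stays only in 14)
Why: Soft enolisation to the silyl enol ether followed by its electrophilic bromination, in which the enol ether is by far the most nucleophilic π system, so one equivalent of NBS at low temperature should be used up before the prenyl and allyl alkenes or C5' of the arene can react.

**Step 12**
Reactants: 7 6-(allyloxy)-2-hydroxy-4-methoxy-3-(3-methylbut-2-en-1-yl)benzaldehyde; 15 2-bromo-1-[4-(allyloxy)-2-methoxy-3-(3-methylbut-2-en-1-yl)phenyl]ethan-1-one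
Product: 16 6-(allyloxy)-2-{2-[4-(allyloxy)-2-methoxy-3-(3-methylbut-2-en-1-yl)phenyl]-2-oxoethoxy}-4-methoxy-3-(3-methylbut-2-en-1-yl)benzaldehyde
Conditions: K2CO3 (1.5 equiv), DMF, 0 °C → rt, stopped at full conversion of 7
Reagents that add atoms: none
Why: Williamson ether synthesis (SN2 at a phenacyl-type bromide), whose high rate allows a mild carbonate base at or below room temperature, where the follow-up Rap–Stoermer aldol condensation of 16 to a 2-aroylbenzofuran is slow.

**Step 13**
Reactants: 16 keto aldehyde (name as in step 12)
Product: 17 (3S)-5-(allyloxy)-3-[4-(allyloxy)-2-methoxy-3-(3-methylbut-2-en-1-yl)phenyl]-3-hydroxy-7-methoxy-8-(3-methylbut-2-en-1-yl)chroman-4-one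
Conditions: cis-2-(pentafluorophenyl)-5a,10b-dihydro-4H,6H-indeno[2,1-b][1,2,4]triazolo[4,3-d][1,4]oxazin-2-ium tetrafluoroborate (20 mol%) of the handedness that delivers 3S, Et3N (20 mol%), 4 Å MS, toluene (0.05 M), Ar, 25 °C
Reagents that add atoms: none
Why: Et3N frees the triazolylidene, which adds to the only aldehyde of 16; proton transfer gives the enaminol (Breslow intermediate), whose carbon C4 now acts as an acyl anion and attacks the tethered aryl ketone carbon C3, and collapse of the adduct returns the carbene and the C4 ketone. The closest known reaction type is the enantioselective carbene-catalysed intramolecular crossed aldehyde–ketone benzoin reaction of 2-(2-aryl-2-oxoethoxy)benzaldehydes to 3-hydroxychroman-4-ones. Ring C closes in a 6-(enolexo)-exo-trig mode through C4, C4a, C8a, O1, C2 and C3. C3 is set by the catalyst: the indane wall shields one face of the enaminol, the enol O–H···O=C hydrogen bond holds the ketone over the open face and ring B turns away from the azolium, so one ketone face is attacked and, with the appropriate enantiomer of the salt, 3S should result. Selectivity is needed against homo-benzoin, against the base-induced 5-exo aldol/dehydration to a 2-aroylbenzofuran and against hydroacylation of the neighbouring O-allyl alkene; the first is excluded because only the aldehyde can become the nucleophile and its two ortho oxygens keep a second aldehyde away, the second is held back by the weak amine base that the acidic N-C6F5 azolium salt allows, and the third is known only at temperatures far above 25 °C.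

**Step 14**
Reactants: 17 (3S)-bis(allyl ether) ketol (name as in step 13)
Product: 18 sophonorol F, (3S)-3,5-dihydroxy-3-[4-hydroxy-2-methoxy-3-(3-methylbut-2-en-1-yl)phenyl]-7-methoxy-8-(3-methylbut-2-en-1-yl)chroman-4-one
Conditions: Pd(PPh3)4 (5 mol%), morpholine (10 equiv), THF, Ar, rt; aq. NH4Cl work-up
Reagents that add atoms: none
Why: Tsuji–Trost-type deallylation, in which zerovalent palladium ionises both aryl allyl ethers to π-allyl complexes that morpholine traps, under near-neutral conditions that leave the C-prenyl groups (no leaving group), both methyl ethers and the tertiary benzylic carbinol with its configuration untouched.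

**Compound list**
1 | 2,4,6-trimethoxybenzaldehyde | COc1cc(OC)c(C=O)c(OC)c1 | starting material
2 | 2,6-dihydroxy-4-methoxybenzaldehyde | COc1cc(O)c(C=O)c(O)c1 | intermediate
3 | 3-chloro-3-methylbut-1-yne | C#CC(C)(C)Cl | starting material
4 | 2-hydroxy-4-methoxy-6-[(2-methylbut-3-yn-2-yl)oxy]benzaldehyde | COc1cc(O)c(C=O)c(OC(C)(C)C#C)c1 | intermediate
5 | 2-(allyloxy)-4-methoxy-6-[(2-methylbut-3-yn-2-yl)oxy]benzaldehyde | COc1cc(OCC=C)c(C=O)c(OC(C)(C)C#C)c1 | intermediate
6 | 2-(allyloxy)-4-methoxy-6-[(2-methylbut-3-en-2-yl)oxy]benzaldehyde | COc1cc(OCC=C)c(C=O)c(OC(C)(C)C=C)c1 | intermediate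
7 | 6-(allyloxy)-2-hydroxy-4-methoxy-3-prenylbenzaldehyde | COc1cc(OCC=C)c(C=O)c(O)c1CC=C(C)C | intermediate
8 | 2,4-dihydroxyacetophenone | CC(=O)c1ccc(O)cc1O | starting material
9 | 1-{2-hydroxy-4-[(2-methylbut-3-yn-2-yl)oxy]phenyl}ethan-1-one | CC(=O)c1ccc(OC(C)(C)C#C)cc1O | intermediate
10 | 1-{2-hydroxy-4-[(2-methylbut-3-en-2-yl)oxy]phenyl}ethan-1-one | CC(=O)c1ccc(OC(C)(C)C=C)cc1O | intermediate
11 | 1-(2,4-dihydroxy-3-prenylphenyl)ethan-1-one | CC(=O)c1ccc(O)c(CC=C(C)C)c1O | intermediate
12 | 1-[4-(allyloxy)-2-hydroxy-3-prenylphenyl]ethan-1-one | CC(=O)c1ccc(OCC=C)c(CC=C(C)C)c1O | intermediate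
13 | 1-[4-(allyloxy)-2-methoxy-3-prenylphenyl]ethan-1-one | CC(=O)c1ccc(OCC=C)c(CC=C(C)C)c1OC | intermediate
14 | {1-[4-(allyloxy)-2-methoxy-3-prenylphenyl]ethenyl}oxy(trimethyl)silane, not isolated | C=C(O[Si](C)(C)C)c1ccc(OCC=C)c(CC=C(C)C)c1OC | intermediate
15 | 2-bromo-1-[4-(allyloxy)-2-methoxy-3-prenylphenyl]ethan-1-one | O=C(CBr)c1ccc(OCC=C)c(CC=C(C)C)c1OC | intermediate
16 | keto aldehyde, 6-(allyloxy)-2-{2-[4-(allyloxy)-2-methoxy-3-prenylphenyl]-2-oxoethoxy}-4-methoxy-3-prenylbenzaldehyde | COc1cc(OCC=C)c(C=O)c(c1CC=C(C)C)OCC(=O)c1ccc(OCC=C)c(CC=C(C)C)c1OC | intermediate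
17 | (3S)-5-(allyloxy)-3-[4-(allyloxy)-2-methoxy-3-prenylphenyl]-3-hydroxy-7-methoxy-8-prenylchroman-4-one | COc1cc(OCC=C)c2c(c1CC=C(C)C)OC[C@@](O)(c1ccc(OCC=C)c(CC=C(C)C)c1OC)C2=O | intermediate
18 | sophonorol F, (3S) | COc1cc(O)c2c(c1CC=C(C)C)OC[C@@](O)(c1ccc(O)c(CC=C(C)C)c1OC)C2=O | target

**Step count**
Total: 14 steps.
Longest linear sequence: 9 steps (steps 6–14, from 8). The ring-A branch (steps 1–5) joins at step 12.

**Steps most likely to fail**

1. Step 13.
- Risk: carbene addition and proton transfer at the electron-rich, doubly ortho-oxygenated aldehyde may be too slow with the bulky chiral carbene, so the base-induced aldol condensation could take over. Facial selectivity at the ketone may also be poor.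
- Fallback: stereocontrol by resolution instead of by the catalyst. It sets out from 16. The small achiral carbene from 2-(pentafluorophenyl)-6,7-dihydro-5H-pyrrolo[2,1-c][1,2,4]triazol-2-ium tetrafluoroborate and Et3N in toluene closes the same bond to give the racemic ketol F1. Preparative chromatography on a chiral stationary phase (amylose tris(3,5-dimethylphenylcarbamate) on silica) separates it into 17, where the route is rejoined, and the 3R enantiomer F2.

2. Step 12.
- Risk: substitution at the hindered, hydrogen-bonded phenoxide may be slow. The longer contact with base then lets the product enolise at C2 and condense with its own aldehyde (Rap–Stoermer path).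
- Fallback: O1–C2 is formed by a neutral redox condensation instead of phenoxide alkylation. It sets out from 15. Sodium formate in aqueous ethanol at reflux displaces bromide to give the formate ester F3, which hydrolyses in the same medium to the hydroxy ketone F4. A Mitsunobu reaction of F4 with phenol 7 (PPh3, DIAD, THF, 0 °C → rt) then gives 16.

3. Step 5.
- Risk: thermal loss of isoprene from the tertiary allyl ether of an ortho-formyl phenol may compete with the [3,3] shift. Prolonged heating may also start the second Claisen shift, that of the O-allyl group.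
- Fallback: direct electrophilic C-prenylation instead of the sigmatropic route. It sets out from 2. Prenyl bromide with KOH in aqueous methanol at 0 °C alkylates the phloroglucinol-type phenoxide at carbon to give 2,6-dihydroxy-4-methoxy-3-prenylbenzaldehyde F5. C3 and C5 are equivalent, so only the extent of alkylation and the C/O selectivity have to be controlled. One equivalent of allyl bromide with K2CO3 in acetone then alkylates the less hindered 6-OH, while the 2-OH, flanked by prenyl and CHO, keeps the chelate. This gives 7.

**Further compounds**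
F1 | step 13 | racemic 5-(allyloxy)-3-[4-(allyloxy)-2-methoxy-3-prenylphenyl]-3-hydroxy-7-methoxy-8-prenylchroman-4-one | COc1cc(OCC=C)c2c(c1CC=C(C)C)OCC(O)(c1ccc(OCC=C)c(CC=C(C)C)c1OC)C2=O
F2 | step 13 | (3R)-5-(allyloxy)-3-[4-(allyloxy)-2-methoxy-3-prenylphenyl]-3-hydroxy-7-methoxy-8-prenylchroman-4-one | COc1cc(OCC=C)c2c(c1CC=C(C)C)OC[C@](O)(c1ccc(OCC=C)c(CC=C(C)C)c1OC)C2=O
F3 | step 12 | 2-[4-(allyloxy)-2-methoxy-3-prenylphenyl]-2-oxoethyl formate | O=COCC(=O)c1ccc(OCC=C)c(CC=C(C)C)c1OC
F4 | step 12 | 1-[4-(allyloxy)-2-methoxy-3-prenylphenyl]-2-hydroxyethan-1-one | O=C(CO)c1ccc(OCC=C)c(CC=C(C)C)c1OC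
F5 | step 5 | 2,6-dihydroxy-4-methoxy-3-prenylbenzaldehyde | COc1cc(O)c(C=O)c(O)c1CC=C(C)C
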